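(All runs are simulated for substances that don't exist; noise was put on by code.)

At early times in gamma, the flask in question, complex with one exchanged climbs 22.2 times as steeply as it later falls, yet it stalls near a quarter of the charge.

| setting | gamma | epsilon | flask |
|---|---|---|---|
| starting complex | 0.14 M | 0.14 M | 0.14 M |
| incoming ligand | 0.56 M | 0.28 M | 0.560 M |
| leaving ligand | 0.070 M | 0.070 M | 0.0700 M |
| protic impurity | 7 mM | 7 mM | 7.00 mM |
| remark | the very flask that is asked about, followed so far | run made earlier |  |
| time |  |  | 12 min |

| run | time / min | complex with one exchanged / % |
|---|---|---|
| gamma | 0.167 | 16.8 |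
| gamma | 0.250 | 20.6 |
| gamma | 0.500 | 24.3 |
| gamma | 0.833 | 24.8 |
| gamma | 1.33 | 23.0 |
| gamma | 2.50 | 17.7 |
| epsilon | 0.167 | 8.9 |
| epsilon | 0.333 | 14.1 |
| epsilon | 0.667 | 16.2 |
| epsilon | 1.33 | 16.5 |
| epsilon | 2.50 | 14.6 |
| epsilon | 5.00 | 10.0 |

(scatter of a reading: 0.5 percentage points)

- time up to 12 min at which complex with one exchanged stands highest
- the amount of complex with one exchanged, in percent of the starting complex charged, at that time



Why the stall? I take the first exchange to run both ways: starting complex and incoming ligand make complex with one exchanged, while that complex and leaving ligand remake them.

What do you compute? Where the two directions balance, their rates are equal, so dividing one by the other removes time. At epsilon's highest reading, 16.5%, each exchange having used one starting complex and one incoming ligand and released one leaving ligand, I get 0.0716. This is the stall quotient, c(complex with one exchanged) times c(leaving ligand) over c(starting complex) times c(incoming ligand), the reaction quotient of a pre-equilibrium.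

Isn't that reading also affected by later loss? Yes, so the quotient is a reading, with that loss and the scatter inside it.

What does it give for gamma? Epsilon has half the incoming ligand, so it is a separate test. Solving the same balance with gamma's charges gives a stall level of 26.0%.

And the time? Gamma reads 24.3% at 0.500 min and 24.8% at 0.833 min, then falls to 17.7% at 2.50 min. I commit to a peak between those first two times, slightly under the stall level.

The forecast gives 0.7 min (0.55 min to 0.95 min) and 25% (24.2% to 25.8%), a little below my stall level, from a “fast reversible equilibrium, held back by released leaving ligand”.

The flask peaks at 0.610 min with 25.5%.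

    starting complex + incoming ligand ⇌ leaving ligand + complex with one exchanged (K = 0.0980, k = 2.48 M⁻¹ min⁻¹)
    complex with one exchanged + incoming ligand ⇌ leaving ligand + complex with two exchanged (K = 3.20, k = 0.513 M⁻¹ min⁻¹)
    protic impurity + starting complex → quenched substrate (k = 22.0 M⁻¹ min⁻¹)
    complex with two exchanged + incoming ligand ⇌ leaving ligand + complex with three exchanged (K = 1.74, k = 3.14 M⁻¹ min⁻¹)
    incoming ligand ⇌ dormant form (K = 3.58, k = 0.108 min⁻¹)

That peak stands 0.50 percentage points below the stall level. Now take the neighbouring flask, with 0.22 M of incoming ligand and the other charges held. The same quotient and balance give a stall level of 13.8%, and that flask's peak, 14.4%, stands above it. At 12.0 min it holds 5.59% of complex with one exchanged and 82.9% of starting complex.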